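## Retrosynthetic overview

1. Target ⇐ its 4-O-benzyl ether (a 4-benzyloxypyridine). The hetero ring is bought as 3-methoxy-2-methylpyridin-4(1H)-one and is never constructed.
2. The carbocycle is the only ring formed, and it is formed last, by the C8–C8a disconnection: intramolecular Minisci acylation of a γ-(pyridin-3-yl) aldehyde onto the free α-C–H of the pyridine.
3. The aldehyde, the C4a–C5 bond and the C5 stereocentre come from one step: enantioselective redox-relay oxidative Heck arylation of (Z)-9-phenylnon-3-en-1-ol with the pyridin-3-ylboronic acid.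
4. Boronic acid ⇐ pyridone (C5 iodination, POCl3, benzyloxide SNAr, I/Mg exchange–borylation). Alkenol ⇐ but-3-yn-1-ol + (5-bromopentyl)benzene, then Lindlar reduction.

The pyridine-oxazoline ligand is defined as the enantiomer that, with the Z-alkenol, gives the (4S)-aldehyde; the sense is checked on the first run.

The target stereocentre was assigned from the SMILES as 5S (priorities C4a > C6 > C1' of the pentyl chain > H).

## Route

Step 1
Reactants: 1 3-methoxy-2-methylpyridin-4(1H)-one
Product: 2 5-iodo-3-methoxy-2-methylpyridin-4(1H)-one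
Conditions: N-iodosuccinimide (1.05 equiv), DMF, rt
Reagents that add atoms: N-iodosuccinimide, O=C1CCC(=O)N1I
Why: Electrophilic aromatic iodination of the enaminone-like 4-pyridone goes to C5, the only free carbon alpha to the ring carbonyl, because C3 is blocked by OMe.

Step 2
Reactants: 2 5-iodo-3-methoxy-2-methylpyridin-4(1H)-one
Product: 3 4-chloro-5-iodo-3-methoxy-2-methylpyridine
Conditions: POCl3 (neat), 100 °C; then ice-water
Reagents that add atoms: phosphoryl chloride, O=P(Cl)(Cl)Cl
Why: Deoxychlorination of a 4-pyridone (O-phosphorylation, then SNAr by chloride) is the standard pyridone-to-4-chloropyridine conversion and leaves the aryl iodide and the methyl ether untouched.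

Step 3
Reactants: 3 4-chloro-5-iodo-3-methoxy-2-methylpyridine
Product: 4 4-(benzyloxy)-5-iodo-3-methoxy-2-methylpyridine
Conditions: BnOH (1.2 equiv), NaH (1.2 equiv), DMF, 0 to 60 °C
Reagents that add atoms: benzyl alcohol, OCc1ccccc1
Why: SNAr (addition–elimination) of benzyloxide occurs only at C4, which is para to the ring nitrogen, while the C5 iodide is meta to N and is not displaced; this gives the O-benzyl ether without the N-benzylation that direct alkylation of the pyridone would risk.

Step 4
Reactants: 4 4-(benzyloxy)-5-iodo-3-methoxy-2-methylpyridine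
Product: 7 [4-(benzyloxy)-5-methoxy-6-methylpyridin-3-yl]boronic acid, via pyridylmagnesium chloride 5 (not isolated), via triisopropoxyborate salt 6 (not isolated)
Conditions: iPrMgCl·LiCl (1.1 equiv), THF, −20 °C; B(OiPr)3 (1.5 equiv), −20 °C to rt; aq HCl, then pH 7
Reagents that add atoms: triisopropyl borate, CC(C)OB(OC(C)C)OC(C)C; water, O
Why: Iodine–magnesium exchange, accelerated by the ortho alkoxy group and compatible with the benzyl ether at low temperature, is followed by borylation of the aryl Grignard and hydrolysis of the borate to the boronic acid.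

Step 5
Reactants: 8 but-3-yn-1-ol; 9 (5-bromopentyl)benzene
Product: 12 9-phenylnon-3-yn-1-ol, via dilithiated but-3-yn-1-ol 10 (not isolated), via lithium 9-phenylnon-3-yn-1-olate 11 (not isolated)
Conditions: n-BuLi (2.1 equiv), THF/DMPU, −78 to 0 °C; then 9, rt; H2O
Reagents that add atoms: none
Why: Acetylide SN2 alkylation of the O,C-dianion with a primary bromide takes place at the more nucleophilic alkynide carbon, so no hydroxyl protection is needed.

Step 6
Reactants: 12 9-phenylnon-3-yn-1-ol
Product: 13 (3Z)-9-phenylnon-3-en-1-ol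
Conditions: H2 (1 atm), Pd/CaCO3 poisoned with Pb(OAc)2, quinoline, EtOAc, rt
Reagents that add atoms: none
Why: Lindlar semihydrogenation delivers H2 syn to the alkyne and stops at the Z-alkene, whose geometric purity matters because the E isomer would give the opposite enantiomer in the next step; nothing but the alkene is formed.

Step 7
Reactants: 7 [4-(benzyloxy)-5-methoxy-6-methylpyridin-3-yl]boronic acid; 13 (3Z)-9-phenylnon-3-en-1-ol
Product: 14 (4S)-4-[4-(benzyloxy)-5-methoxy-6-methylpyridin-3-yl]-9-phenylnonanal
Conditions: 7 (2.5 equiv), Pd(MeCN)2(OTs)2 (6 mol %), Cu(OTf)2 (6 mol %), 4-tert-butyl-2-[5-(trifluoromethyl)pyridin-2-yl]-4,5-dihydrooxazole (13 mol %, its enantiomer chosen for the 4S aldehyde), TsOH·H2O (1 equiv per 7), 3 Å MS, O2 (1 atm), DMF, rt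
Reagents that add atoms: none
Why: Proposed new method: the enantioselective redox-relay oxidative Heck arylation of Z-homoallylic alcohols with arylboronic acids is extended to a basic pyridylboronic acid that TsOH keeps N-protonated so it cannot displace the pyridine-oxazoline ligand from cationic divalent palladium (the relay tolerates strong acid, since its diazonium variant releases HBF4); transmetalation gives aryl–Pd, the enantiodetermining migratory insertion puts the now electron-poor aryl group on the alkene carbon remote from OH under control of the ligand tert-butyl group and so sets the 4S centre, and repeated beta-hydride elimination and reinsertion walk palladium to C1, where the aldehyde is released and zerovalent palladium is reoxidised by Cu(OTf)2/O2; the closest known reaction type is the Sigman-type oxidative boron-Heck relay arylation with electron-poor arylboronic acids.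

Step 8
Reactants: 14 (4S)-4-[4-(benzyloxy)-5-methoxy-6-methylpyridin-3-yl]-9-phenylnonanal
Product: 15 (5S)-4-(benzyloxy)-3-methoxy-2-methyl-5-(5-phenylpentyl)-6,7-dihydroquinolin-8(5H)-one
Conditions: t-BuOOH (70% aq, 3 equiv, slow addition), FeSO4·7H2O (20 mol %), TFA (2 equiv), MeCN, 0.02 M, rt
Reagents that add atoms: none
Why: Intramolecular Minisci acylation, in which t-BuO• (from divalent iron and t-BuOOH) abstracts the aldehyde hydrogen, the nucleophilic acyl radical closes 6-exo onto C2–H of the N-protonated pyridin-3-yl ring (the only free position ortho to the tether and alpha to N+, since attack at the OBn-bearing carbon is reversible and unproductive) and trivalent iron oxidises the adduct back to the aromatic ketone; the stereocentre takes no part, and its benzylic C–H next to the pyridinium is polarity-mismatched for abstraction.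

Step 9
Reactants: 15 (5S)-4-(benzyloxy)-3-methoxy-2-methyl-5-(5-phenylpentyl)-6,7-dihydroquinolin-8(5H)-one
Product: 16 (5S)-3-methoxy-2-methyl-5-(5-phenylpentyl)-1,5,6,7-tetrahydroquinoline-4,8-dione (target CNP0533270.1)
Conditions: H2 (1 atm), Pd/C (10% Pd on carbon), EtOAc/EtOH, rt, stopped after 1 equiv H2
Reagents that add atoms: none
Why: Catalytic hydrogenolysis of the benzyl aryl ether is much faster than reduction of the 2-acylpyridine ketone or the phenyl ring and releases the 4-hydroxypyridine, which rests as its 4-pyridone tautomer 16 with the 5S centre untouched.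

## Compound list

1 | 3-methoxy-2-methylpyridin-4(1H)-one | COc1c(C)[nH]ccc1=O | starting material
2 | 5-iodo-3-methoxy-2-methylpyridin-4(1H)-one | COc1c(C)[nH]cc(I)c1=O | intermediate
3 | 4-chloro-5-iodo-3-methoxy-2-methylpyridine | COc1c(C)ncc(I)c1Cl | intermediate
4 | 4-(benzyloxy)-5-iodo-3-methoxy-2-methylpyridine | COc1c(C)ncc(I)c1OCc1ccccc1 | intermediate
5 | [4-(benzyloxy)-5-methoxy-6-methylpyridin-3-yl]magnesium chloride (LiCl complex) | COc1c(C)ncc([Mg]Cl)c1OCc1ccccc1 | intermediate
6 | chloromagnesium [4-(benzyloxy)-5-methoxy-6-methylpyridin-3-yl]tri(propan-2-yloxy)borate | COc1c(C)ncc([B-](OC(C)C)(OC(C)C)OC(C)C)c1OCc1ccccc1.[Mg+]Cl | intermediate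
7 | [4-(benzyloxy)-5-methoxy-6-methylpyridin-3-yl]boronic acid | COc1c(C)ncc(B(O)O)c1OCc1ccccc1 | intermediate
8 | but-3-yn-1-ol | OCCC#C | starting material
9 | (5-bromopentyl)benzene | BrCCCCCc1ccccc1 | starting material
10 | lithium 4-lithiobut-3-yn-1-olate | [Li]OCCC#C[Li] | intermediate
11 | lithium 9-phenylnon-3-yn-1-olate | [Li]OCCC#CCCCCCc1ccccc1 | intermediate
12 | 9-phenylnon-3-yn-1-ol | OCCC#CCCCCCc1ccccc1 | intermediate
13 | (3Z)-9-phenylnon-3-en-1-ol | OCC/C=C\CCCCCc1ccccc1 | intermediate
14 | (4S)-4-[4-(benzyloxy)-5-methoxy-6-methylpyridin-3-yl]-9-phenylnonanal | COc1c(C)ncc(c1OCc1ccccc1)[C@@H](CCCCCc1ccccc1)CCC=O | intermediate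
15 | (5S)-4-(benzyloxy)-3-methoxy-2-methyl-5-(5-phenylpentyl)-6,7-dihydroquinolin-8(5H)-one | COc1c(C)nc2c(c1OCc1ccccc1)[C@@H](CCCCCc1ccccc1)CCC2=O | intermediate
16 | (5S)-3-methoxy-2-methyl-5-(5-phenylpentyl)-1,5,6,7-tetrahydroquinoline-4,8-dione | COc1c(C)[nH]c2c(c1=O)[C@@H](CCCCCc1ccccc1)CCC2=O | target

## Step count and risks

Total step count: 9.
Longest linear sequence: 7 steps (steps 1, 2, 3, 4, 7, 8, 9); the alkenol branch is 2 steps (5, 6).

The three steps most likely to fail are listed below, each with its fallback.

Risk 1, the relay Heck reaction (step 7). The pyridine nitrogen may still bind palladium, the aryl group may add in part to the alkene carbon nearer OH, and the sense of induction is to be established on the first run. The fallback sets out from 4 (with 9 as the alkyl source) and comes back at 14. It sets the centre by copper-catalysed asymmetric conjugate addition instead. Heck coupling of 4 with ethyl acrylate (Pd(OAc)2, P(o-tol)3, Et3N, DMF, 100 °C) gives ethyl (2E)-3-[4-(benzyloxy)-5-methoxy-6-methylpyridin-3-yl]prop-2-enoate F1. The Grignard reagent made from 9 and Mg, (5-phenylpentyl)magnesium bromide F2, is added to F1 with CuI and the Tol-BINAP antipode that gives the S product (t-BuOMe, −40 °C). This gives ethyl (3S)-3-[4-(benzyloxy)-5-methoxy-6-methylpyridin-3-yl]-8-phenyloctanoate F3. Reduction with iBu2AlH at −78 °C gives (3S)-3-[4-(benzyloxy)-5-methoxy-6-methylpyridin-3-yl]-8-phenyloctanal F4. Wittig methoxymethylenation (Ph3P=CHOMe from (methoxymethyl)triphenylphosphonium chloride and KN(SiMe3)2) gives 4-(benzyloxy)-3-methoxy-5-[(4S)-1-methoxy-9-phenylnon-1-en-4-yl]-2-methylpyridine F5. Hydrolysis of this enol ether with aqueous HCl in THF returns 14.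

Risk 2, the Minisci ring closure (step 8). The aldehyde may be over-oxidised to the acid, the acyl radical may lose CO, or hydrogen abstraction at benzylic sites may compete. The fallback sets out from 14 and comes back at 15. It generates the acyl radical reductively from a selenoester on the unprotonated pyridine, with no peroxide and no acid. Pinnick oxidation (NaClO2, NaH2PO4, 2-methylbut-2-ene, t-BuOH/H2O) gives (4S)-4-[4-(benzyloxy)-5-methoxy-6-methylpyridin-3-yl]-9-phenylnonanoic acid F6. Treatment with PhSeSePh and PBu3 in CH2Cl2 gives Se-phenyl (4S)-4-[4-(benzyloxy)-5-methoxy-6-methylpyridin-3-yl]-9-phenylnonaneselenoate F7. Heating F7 with (Me3Si)3SiH and AIBN (added in portions, more than 1 equiv, to rearomatise the adduct) in benzene at 80 °C closes the ring to 15.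

Risk 3, the boronic acid (step 4). The magnesiated pyridine may decompose, or the amphoteric boronic acid may be lost or protodeboronated on isolation. The fallback sets out from 4 and comes back at 7. It makes the C–B bond by palladium catalysis instead. Miyaura borylation (Pd(dppf)Cl2, B2pin2, KOAc, dioxane, 85 °C) gives 4-(benzyloxy)-3-methoxy-2-methyl-5-(4,4,5,5-tetramethyl-1,3,2-dioxaborolan-2-yl)pyridine F8, which is isolated by chromatography. Oxidative cleavage of the pinacol unit with NaIO4 and NH4OAc in acetone/water then gives 7.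

## Further compounds

F1 | step 7 | ethyl (2E)-3-[4-(benzyloxy)-5-methoxy-6-methylpyridin-3-yl]prop-2-enoate | CCOC(=O)/C=C/c1cnc(C)c(OC)c1OCc1ccccc1
F2 | step 7 | (5-phenylpentyl)magnesium bromide | Br[Mg]CCCCCc1ccccc1
F3 | step 7 | ethyl (3S)-3-[4-(benzyloxy)-5-methoxy-6-methylpyridin-3-yl]-8-phenyloctanoate | CCOC(=O)C[C@H](CCCCCc1ccccc1)c1cnc(C)c(OC)c1OCc1ccccc1
F4 | step 7 | (3S)-3-[4-(benzyloxy)-5-methoxy-6-methylpyridin-3-yl]-8-phenyloctanal | O=CC[C@H](CCCCCc1ccccc1)c1cnc(C)c(OC)c1OCc1ccccc1
F5 | step 7 | 4-(benzyloxy)-3-methoxy-5-[(4S)-1-methoxy-9-phenylnon-1-en-4-yl]-2-methylpyridine (E/Z mixture) | COC=CC[C@H](CCCCCc1ccccc1)c1cnc(C)c(OC)c1OCc1ccccc1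
F6 | step 8 | (4S)-4-[4-(benzyloxy)-5-methoxy-6-methylpyridin-3-yl]-9-phenylnonanoic acid | COc1c(C)ncc(c1OCc1ccccc1)[C@@H](CCCCCc1ccccc1)CCC(=O)O
F7 | step 8 | Se-phenyl (4S)-4-[4-(benzyloxy)-5-methoxy-6-methylpyridin-3-yl]-9-phenylnonaneselenoate | COc1c(C)ncc(c1OCc1ccccc1)[C@@H](CCCCCc1ccccc1)CCC(=O)[Se]c1ccccc1
F8 | step 4 | 4-(benzyloxy)-3-methoxy-2-methyl-5-(4,4,5,5-tetramethyl-1,3,2-dioxaborolan-2-yl)pyridine | COc1c(C)ncc(B2OC(C)(C)C(C)(C)O2)c1OCc1ccccc1
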